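A direct plan would buy the arene: 3,5-dimethoxy-2-methylbenzaldehyde A1 would be taken by olefination, asymmetric epoxidation and methyl-alane opening to arylbutanol A2. A2 would become on one branch dihydroisocoumarin A3 and on the other the free resorcinol A4. A3 and A4 would be joined through an ortho-quinone methide made from A3 and acetaldehyde to give dyad A5, and an orthoformate would close the last pyran.
Its weakest steps would be:
(a) the build-up of the CH(CH3)–CH(OH)CH3 side chain on the arene: four operations and two reagent-controlled centres for four carbons that a chiral-pool ester holds almost ready-made;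
(b) the quinone methide Friedel–Crafts union: the linker stereocentre would be made between two hexasubstituted rings with no substrate bias (C3/C4 are para to it), on an untested chiral-acid/dioxaborin combination and on the most valuable material;
(c) the final formylation–cyclisation of the whole dyad: an electrophile would have to find one ring carbon among four free phenols on an acid-labile bis(ortho-hydroxyaryl)ethane (retro-Friedel–Crafts, epimerisation) in the last step.

Plan of the new route.
Feature used: in each half C7 lies between the oxygen-bearing ring carbons C6 and C8, so C6–C7–CH(CH3)–C7′–C6′ is 3-methylglutaric acid with the linker carbon as its prochiral C3. The rest of each half (C8, C8a, C1, O2, C3, C4, C4a, C5, all methyls) is one C10 acid, 7.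
Cuts: C7–C8 and C5–C6 in both carbocycles, so the target is anhydride 8 plus two molecules of 7 (stereodyad from methyl (R)-3-hydroxybutanoate by one alkylation).
Ring order: the lactone ring comes first (in 7); carbocycle A is then closed (steps 7–8) and its lactone reduced to an acetal; carbocycle B is closed the same way (steps 13–14); the quinone methide is unveiled last.
The weak steps do not arise: the linker centre is fixed at the start by desymmetrising an achiral anhydride; no side chain is built on an arene; there is no quinone methide coupling and no late formylation, because C1 arrives inside 7 and the last step is a hydrolysis only.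

Key step: step 8

Remark: of the pseudo-enantiomeric catalysts (DHQD)2AQN and (DHQ)2AQN, the one that delivers (S)-9 is meant; its sense of induction for this anhydride is assumed, not recalled with certainty.
Remark: ring atoms are numbered as in isochroman (C1, O2, C3, C4, C4a, C5–C8, C8a); the carbocycle closures are 6-endo.
Remark: acid chloride 11 is moisture-sensitive and would be made by step 6 freshly for each of its two uses (steps 7 and 13).

Step 1
Reactants: 1 methyl (R)-3-hydroxybutanoate
Product: 2 methyl (2R,3R)-3-hydroxy-2-methylbutanoate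
Conditions: LiN(iPr)2 (2.2 eq), THF, −78 → −20 °C; MeI (1.3 eq), DMPU, −78 → 0 °C; H2O
Reagents that add atoms: iodomethane CI
Why: Fráter–Seebach alkylation; the chelated alkoxide–enolate dianion is methylated anti to the C3 methyl, which sets the new centre (future C4) relative to the purchased carbinol centre (future C3) and gives the anti (2R,3R) dyad used in both halves.

Step 2
Reactants: 2 methyl (2R,3R)-3-hydroxy-2-methylbutanoate
Product: 4 (4R,5R)-5-hydroxy-4-methylhexan-3-one, via Weinreb amide 3 (not isolated)
Conditions: MeNH(OMe)·HCl (1.6 eq), iPrMgCl (4.2 eq), THF, −20 °C; then EtMgBr (2.0 eq), −20 → 0 °C; H2O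
Reagents that add atoms: ethylmagnesium bromide CC[Mg]Br
Why: Weinreb ketone synthesis run in one flask (ester aminolysis by the chloromagnesium amide, then Grignard addition); the chelated tetrahedral intermediate stops at the ketone and the α-centre, held in the magnesium alkoxide chelate, should not epimerise.

Step 3
Reactants: 4 (4R,5R)-5-hydroxy-4-methylhexan-3-one; 5 Meldrum's acid (2,2-dimethyl-1,3-dioxane-4,6-dione)
Product: 7 (5S,6R)-4-ethyl-5,6-dimethyl-2-oxo-5,6-dihydro-2H-pyran-3-carboxylic acid, via alkylidene Meldrum's acid 6 (not isolated)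
Conditions: TiCl4 (2.2 eq), pyridine (5 eq), THF, 0 °C → rt; then 45 °C; dilute HCl work-up
Reagents that add atoms: none
Why: Lehnert-type Knoevenagel condensation of the ketone with Meldrum's acid, then intramolecular alcoholysis of the alkylidene Meldrum's acid by the δ-hydroxyl (as in coumarin-3-carboxylic acid synthesis), which closes the lactone, releases acetone and leaves the second carbonyl as the free acid; the two Meldrum carbonyls are equivalent, so alkene geometry is no issue.

Step 4
Reactants: 8 3-methylglutaric anhydride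
Product: 9 (S)-5-methoxy-3-methyl-5-oxopentanoic acid
Conditions: (DHQD)2AQN (10 mol%), MeOH (10 eq), Et2O, −40 °C
Reagents that add atoms: methanol CO
Why: cinchona-alkaloid-catalysed enantioselective methanolysis of a prochiral cyclic anhydride (desymmetrisation); the catalyst chooses one of two enantiotopic carbonyl groups and so turns the prochiral C3 into the S centre that becomes the linker carbon.

Step 5
Reactants: 9 (S)-5-methoxy-3-methyl-5-oxopentanoic acid
Product: 10 methyl (3R)-3-methyl-5-oxo-5-(phenylsulfanyl)pentanoate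
Conditions: PhSH (1.2 eq), DCC (1.1 eq), DMAP (5 mol%), CH2Cl2, 0 °C → rt
Reagents that add atoms: thiophenol Sc1ccccc1
Why: Steglich thioesterification of the free acid arm; the stereocentre is β to both carbonyl groups and cannot epimerise, and the S-phenyl thioester is the only arm that enolises in step 7 (the descriptor changes to R by priority only).

Step 6
Reactants: 7 (5S,6R)-4-ethyl-5,6-dimethyl-2-oxo-5,6-dihydro-2H-pyran-3-carboxylic acid
Product: 11 (5S,6R)-4-ethyl-5,6-dimethyl-2-oxo-5,6-dihydro-2H-pyran-3-carbonyl chloride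
Conditions: (COCl)2 (1.2 eq), DMF (cat.), CH2Cl2, 0 °C → rt; evaporate, strip with toluene; used crude
Reagents that add atoms: oxalyl chloride O=C(Cl)C(=O)Cl
Why: acid chloride formation through the Vilsmeier chloroiminium species; without added base the γ-hydrogens are not removed, so no vinylketene forms, and the lactone and both stereocentres are untouched.

Step 7
Reactants: 10 methyl (3R)-3-methyl-5-oxo-5-(phenylsulfanyl)pentanoate; 11 (5S,6R)-4-ethyl-5,6-dimethyl-2-oxo-5,6-dihydro-2H-pyran-3-carbonyl chloride
Product: 12 methyl (3R)-4-{[(5S,6R)-4-ethyl-5,6-dimethyl-2-oxo-5,6-dihydro-2H-pyran-3-yl]carbonyl}-3-methyl-5-oxo-5-(phenylsulfanyl)pentanoate (C4 epimers/enol tautomers)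
Conditions: 10 (1.0 eq), 11 (1.1 eq), MgBr2·OEt2 (2.5 eq), iPr2NEt (3 eq), CH2Cl2, 0 °C → rt
Reagents that add atoms: none
Why: soft-enolisation crossed Claisen acylation of an S-phenyl thioester by an acid chloride; only the thioester α-CH2 (C7) is acidic enough for magnesium bromide/amine, the methyl ester arm and the lactone are untouched, and the product is held as its magnesium chelate so no second acylation occurs; this forms C7–C8.

Step 8
Reactants: 12 methyl (3R)-4-{[(5S,6R)-4-ethyl-5,6-dimethyl-2-oxo-5,6-dihydro-2H-pyran-3-yl]carbonyl}-3-methyl-5-oxo-5-(phenylsulfanyl)pentanoate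
Product: 14 methyl (3R)-3-[(3R,4S)-6,8-dihydroxy-3,4,5-trimethyl-1-oxoisochroman-7-yl]butanoate, via acylketene 13 (not isolated)
Conditions: AgO2CCF3 (1.3 eq), Et3N (3 eq), THF (0.01 M), 0 → 45 °C
Reagents that add atoms: none
Why: Proposed new method: the thiophilic silver salt removes thiophenolate from the enolised β-keto thioester (the way such thioesters serve as acylketene sources for esters and amides) and gives acylketene 13, O=C6=C7(R)–C8(=O)–; triethylamine then moves a proton from the ethyl CH2 (C5, vinylogous to both C8=O and the lactone C1=O) to O8, so that ketene, enol C8=C8a and the new ethylidene C4a=C5 form a 3-hydroxy-dienylketene held s-cis by two exocyclic double bonds on adjacent lactone carbons. This triene closes between C6 and C5 by 6π-electrocyclisation (equally, C-acylation of the dienolate γ-carbon by the ketene), and tautomerisation of the cyclohexadienone gives the resorcinol. The closest known reaction types are the last stage of the Danheiser benzannulation, where a 3-oxy-dienylketene of the same connectivity electrocyclises to a resorcinol, and the benzannulation of dienoic acids through dienylketenes. The carbocycle C5–C6–C7–C8–C8a–C4a is closed 6-endo across the existing lactone ring, which fixes all six substituents without any regiochemical choice. No stereocentre is formed, and C3, C4 and the linker centre are spectators. The selectivity needed is enolisation toward the ethyl group and not toward ring carbon C4: closure through C4 would require a bridgehead alkene in a bicyclo[3.3.1] frame and is unproductive, and high dilution keeps the ketene from dimerising or acylating product phenol.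

Step 9
Reactants: 14 methyl (3R)-3-[(3R,4S)-6,8-dihydroxy-3,4,5-trimethyl-1-oxoisochroman-7-yl]butanoate
Product: 15 methyl (3R)-3-[(3R,4S)-6,8-bis(methoxymethoxy)-3,4,5-trimethyl-1-oxoisochroman-7-yl]butanoate
Conditions: NaH (2.5 eq), MeOCH2Cl (3 eq), DMF, 0 °C → rt
Reagents that add atoms: chloromethyl methyl ether COCCl
Why: Williamson etherification of the two phenoxides; the MOM groups free the lactone carbonyl from phenoxide conjugation for step 11 and tolerate hydroxide, hydride and amide base.

Step 10
Reactants: 15 methyl (3R)-3-[(3R,4S)-6,8-bis(methoxymethoxy)-3,4,5-trimethyl-1-oxoisochroman-7-yl]butanoate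
Product: 16 (3R)-3-[(3R,4S)-6,8-bis(methoxymethoxy)-3,4,5-trimethyl-1-oxoisochroman-7-yl]butanoic acid
Conditions: LiOH (1.5 eq), THF–H2O 3:1, 0 °C; 1 M HCl to pH 4
Reagents that add atoms: lithium hydroxide [Li+].[OH-]
Why: saponification; hydroxide attacks the unhindered aliphatic methyl ester while the lactone carbonyl, flanked by two ortho substituents, is shielded (a lactone opened by accident should re-close at pH 4).

Step 11
Reactants: 16 (3R)-3-[(3R,4S)-6,8-bis(methoxymethoxy)-3,4,5-trimethyl-1-oxoisochroman-7-yl]butanoic acid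
Product: 18 (3R)-3-[(3R,4S)-1-methoxy-6,8-bis(methoxymethoxy)-3,4,5-trimethylisochroman-7-yl]butanoic acid (C1 epimers), via lactol 17 (not isolated)
Conditions: iBu2AlH (2.2 eq), CH2Cl2, −78 °C; aq. potassium sodium tartrate; then MeOH, PPTS (10 mol%), rt
Reagents that add atoms: methanol CO
Why: half-reduction of the aryl lactone to the lactol by diisobutylaluminium hydride at −78 °C (the first equivalent turns the acid into an aluminium carboxylate that should be inert at this temperature), then acid-catalysed acetalisation of the electron-rich benzylic lactol; C1 of the future quinone methide reaches the aldehyde level before ring B exists, so two lactones never have to be told apart.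

Step 12
Reactants: 18 (3R)-3-[(3R,4S)-1-methoxy-6,8-bis(methoxymethoxy)-3,4,5-trimethylisochroman-7-yl]butanoic acid
Product: 19 S-phenyl (3R)-3-[(3R,4S)-1-methoxy-6,8-bis(methoxymethoxy)-3,4,5-trimethylisochroman-7-yl]butanethioate
Conditions: PhSH (1.2 eq), DCC (1.1 eq), DMAP (5 mol%), CH2Cl2, 0 °C
Reagents that add atoms: thiophenol Sc1ccccc1
Why: Steglich thioesterification under neutral conditions that leave the cyclic acetal and the MOM ethers intact.

Step 13
Reactants: 19 S-phenyl (3R)-3-[(3R,4S)-1-methoxy-6,8-bis(methoxymethoxy)-3,4,5-trimethylisochroman-7-yl]butanethioate; 11 (5S,6R)-4-ethyl-5,6-dimethyl-2-oxo-5,6-dihydro-2H-pyran-3-carbonyl chloride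
Product: 20 S-phenyl (3R)-2-{[(5S,6R)-4-ethyl-5,6-dimethyl-2-oxo-5,6-dihydro-2H-pyran-3-yl]carbonyl}-3-[(3R,4S)-1-methoxy-6,8-bis(methoxymethoxy)-3,4,5-trimethylisochroman-7-yl]butanethioate (C2 epimers/enol tautomers)
Conditions: 19, LiN(SiMe3)2 (2.1 eq), THF, −78 °C; 11 (1.1 eq) in THF added slowly; AcOH, −78 °C
Reagents that add atoms: none
Why: crossed Claisen acylation of the thioester lithium enolate at −78 °C (amide base instead of magnesium bromide, because a Lewis acid would ionise the cyclic acetal); the second equivalent of base deprotonates the more acidic β-keto thioester as it forms, so proton transfer does not quench unreacted enolate and the product is protected from a second acylation; this forms C7′–C8′.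

Step 14
Reactants: 20 S-phenyl (3R)-2-{[(5S,6R)-4-ethyl-5,6-dimethyl-2-oxo-5,6-dihydro-2H-pyran-3-yl]carbonyl}-3-[(3R,4S)-1-methoxy-6,8-bis(methoxymethoxy)-3,4,5-trimethylisochroman-7-yl]butanethioate
Product: 22 (3R,4S)-6,8-dihydroxy-7-{(1R)-1-[(3R,4S)-1-methoxy-6,8-bis(methoxymethoxy)-3,4,5-trimethylisochroman-7-yl]ethyl}-3,4,5-trimethylisochroman-1-one (acetal epimers), via acylketene 21 (not isolated)
Conditions: AgO2CCF3 (1.3 eq), Et3N (3 eq), THF (0.01 M), 0 → 45 °C
Reagents that add atoms: none
Why: Proposed new method: same ring closure as step 8 (silver-assisted loss of thiophenolate to acylketene 21, amine-mediated enolisation toward the ethyl CH2, 6π-electrocyclisation of the 3-hydroxy-dienylketene between C6′ and C5′, tautomerisation to the resorcinol), with the Danheiser dienylketene electrocyclisation as closest known reaction type; the amine buffer protects the acetal and MOM groups, no stereocentre is formed, and the linker centre, now flanked by one arene and one acyl-bearing carbon, has no pathway to epimerise.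

Step 15
Reactants: 22 (3R,4S)-6,8-dihydroxy-7-{(1R)-1-[(3R,4S)-1-methoxy-6,8-bis(methoxymethoxy)-3,4,5-trimethylisochroman-7-yl]ethyl}-3,4,5-trimethylisochroman-1-one
Product: 23 dicitrinone H
Conditions: 1 M HCl, THF–H2O 4:1, 40 °C; extract; dry azeotropically with toluene
Reagents that add atoms: none
Why: acid hydrolysis of the two MOM ethers and of the cyclic acetal; the 6,8-dihydroxy lactol should lose water to the quinone methide (the citrinin chromophore) on drying, no alcohol cosolvent is used because such quinone methides add alcohols at C1, and the ring B lactone, the four ring stereocentres and the linker centre are untouched.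

**Compound list**
1 | methyl (R)-3-hydroxybutanoate | C[C@@H](O)CC(=O)OC | starting material
2 | methyl (2R,3R)-3-hydroxy-2-methylbutanoate | C[C@@H](O)[C@@H](C)C(=O)OC | intermediate
3 | (2R,3R)-3-hydroxy-N-methoxy-N,2-dimethylbutanamide (Weinreb amide; not isolated) | C[C@@H](O)[C@@H](C)C(=O)N(C)OC | intermediate
4 | (4R,5R)-5-hydroxy-4-methylhexan-3-one | C[C@@H](O)[C@@H](C)C(=O)CC | intermediate
5 | Meldrum's acid (2,2-dimethyl-1,3-dioxane-4,6-dione) | CC1(C)OC(=O)CC(=O)O1 | starting material
6 | 5-[(4S,5R)-5-hydroxy-4-methylhexan-3-ylidene]-2,2-dimethyl-1,3-dioxane-4,6-dione (not isolated) | C[C@@H](O)[C@@H](C)C(CC)=C1C(=O)OC(C)(C)OC1=O | intermediate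
7 | (5S,6R)-4-ethyl-5,6-dimethyl-2-oxo-5,6-dihydro-2H-pyran-3-carboxylic acid | CCC1=C(C(=O)O)C(=O)O[C@H](C)[C@H]1C | intermediate
8 | 3-methylglutaric anhydride (4-methyloxane-2,6-dione) | CC1CC(=O)OC(=O)C1 | starting material
9 | (S)-5-methoxy-3-methyl-5-oxopentanoic acid | OC(=O)C[C@H](C)CC(=O)OC | intermediate
10 | methyl (3R)-3-methyl-5-oxo-5-(phenylsulfanyl)pentanoate | COC(=O)C[C@@H](C)CC(=O)Sc1ccccc1 | intermediate
11 | (5S,6R)-4-ethyl-5,6-dimethyl-2-oxo-5,6-dihydro-2H-pyran-3-carbonyl chloride (used crude) | CCC1=C(C(Cl)=O)C(=O)O[C@H](C)[C@H]1C | intermediate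
12 | methyl (3R)-4-{[(5S,6R)-4-ethyl-5,6-dimethyl-2-oxo-5,6-dihydro-2H-pyran-3-yl]carbonyl}-3-methyl-5-oxo-5-(phenylsulfanyl)pentanoate (C4 epimers/enol tautomers) | COC(=O)C[C@@H](C)C(C(=O)Sc1ccccc1)C(=O)C1=C(CC)[C@H](C)[C@@H](C)OC1=O | intermediate
13 | acylketene from 12 by loss of thiophenol: methyl (3R)-4-{[(5S,6R)-4-ethyl-5,6-dimethyl-2-oxo-5,6-dihydro-2H-pyran-3-yl]carbonyl}-3-methyl-5-oxopent-4-enoate (not isolated) | COC(=O)C[C@@H](C)C(=C=O)C(=O)C1=C(CC)[C@H](C)[C@@H](C)OC1=O | intermediate
14 | methyl (3R)-3-[(3R,4S)-6,8-dihydroxy-3,4,5-trimethyl-1-oxoisochroman-7-yl]butanoate | COC(=O)C[C@@H](C)c1c(O)c(C)c2c(c1O)C(=O)O[C@H](C)[C@H]2C | intermediate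
15 | methyl (3R)-3-[(3R,4S)-6,8-bis(methoxymethoxy)-3,4,5-trimethyl-1-oxoisochroman-7-yl]butanoate | COC(=O)C[C@@H](C)c1c(OCOC)c(C)c2c(c1OCOC)C(=O)O[C@H](C)[C@H]2C | intermediate
16 | (3R)-3-[(3R,4S)-6,8-bis(methoxymethoxy)-3,4,5-trimethyl-1-oxoisochroman-7-yl]butanoic acid | OC(=O)C[C@@H](C)c1c(OCOC)c(C)c2c(c1OCOC)C(=O)O[C@H](C)[C@H]2C | intermediate
17 | (3R)-3-[(3R,4S)-1-hydroxy-6,8-bis(methoxymethoxy)-3,4,5-trimethylisochroman-7-yl]butanoic acid (lactol, C1 epimers; not isolated) | OC(=O)C[C@@H](C)c1c(OCOC)c(C)c2c(c1OCOC)C(O)O[C@H](C)[C@H]2C | intermediate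
18 | (3R)-3-[(3R,4S)-1-methoxy-6,8-bis(methoxymethoxy)-3,4,5-trimethylisochroman-7-yl]butanoic acid (C1 epimers) | OC(=O)C[C@@H](C)c1c(OCOC)c(C)c2c(c1OCOC)C(OC)O[C@H](C)[C@H]2C | intermediate
19 | S-phenyl (3R)-3-[(3R,4S)-1-methoxy-6,8-bis(methoxymethoxy)-3,4,5-trimethylisochroman-7-yl]butanethioate (C1 epimers) | O=C(C[C@@H](C)c1c(OCOC)c(C)c2c(c1OCOC)C(OC)O[C@H](C)[C@H]2C)Sc1ccccc1 | intermediate
20 | S-phenyl (3R)-2-{[(5S,6R)-4-ethyl-5,6-dimethyl-2-oxo-5,6-dihydro-2H-pyran-3-yl]carbonyl}-3-[(3R,4S)-1-methoxy-6,8-bis(methoxymethoxy)-3,4,5-trimethylisochroman-7-yl]butanethioate (C2 epimers/enol tautomers) | O=C(Sc1ccccc1)C([C@@H](C)c1c(OCOC)c(C)c2c(c1OCOC)C(OC)O[C@H](C)[C@H]2C)C(=O)C1=C(CC)[C@H](C)[C@@H](C)OC1=O | intermediate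
21 | acylketene from 20 by loss of thiophenol (ketene on the former thioester carbon; all centres as in 20; not isolated) | O=C=C([C@@H](C)c1c(OCOC)c(C)c2c(c1OCOC)C(OC)O[C@H](C)[C@H]2C)C(=O)C1=C(CC)[C@H](C)[C@@H](C)OC1=O | intermediate
22 | (3R,4S)-6,8-dihydroxy-7-{(1R)-1-[(3R,4S)-1-methoxy-6,8-bis(methoxymethoxy)-3,4,5-trimethylisochroman-7-yl]ethyl}-3,4,5-trimethylisochroman-1-one (acetal epimers) | COC1O[C@H](C)[C@@H](C)c2c(C)c(OCOC)c([C@H](C)c3c(O)c(C)c4c(c3O)C(=O)O[C@H](C)[C@H]4C)c(OCOC)c12 | intermediate
23 | dicitrinone H: (3R,4S)-6,8-dihydroxy-7-[(1R)-1-[(3R,4S)-6-hydroxy-3,4,5-trimethyl-8-oxo-3,4-dihydro-8H-isochromen-7-yl]ethyl]-3,4,5-trimethylisochroman-1-one | CC1=C2C(=CO[C@H](C)[C@H]2C)C(=O)C([C@H](C)c2c(O)c(C)c3c(c2O)C(=O)O[C@H](C)[C@H]3C)=C1O | target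

Total step count: 15. Longest linear sequence: 13 steps (steps 1–3, 6, then 7–15); the branch from anhydride 8 (steps 4–5) joins at step 7.

Steps most likely to fail:

1. Step 8 (proposed method). The acylketene could dimerise or acylate product phenol instead of closing, or enolisation toward the ethyl group could be too slow. The fallback is a stepwise anionic closure from 12 with standard reaction types. O-Methylation of the β-dicarbonyl enol (Me3SiCHN2, MeOH–toluene) would give the enol methyl ether methyl (3R)-4-{methoxy[(5S,6R)-4-ethyl-5,6-dimethyl-2-oxo-5,6-dihydro-2H-pyran-3-yl]methylidene}-3-methyl-5-oxo-5-(phenylsulfanyl)pentanoate F1, which has no acidic C7–H. LiN(SiMe3)2 (THF, −78 → 0 °C) would then deprotonate the ethyl CH2, and the γ-carbanion would close onto the thioester (vinylogous Dieckmann condensation) to methyl (3R)-3-[(3R,4S)-6-hydroxy-8-methoxy-3,4,5-trimethyl-1-oxoisochroman-7-yl]butanoate F2. BCl3 (CH2Cl2, −78 °C), which cleaves a methyl ether next to a chelating carbonyl, would bring the route back to 14.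

2. Step 14 (proposed method). Beyond the risks of step 8, the cyclic acetal could ionise or MOM groups could be lost under silver and thiol. The fallback runs the same anionic sequence from 20. Me3SiCHN2 would give the O-methyl enol ether of 20 F3. LiN(SiMe3)2 would close it to the 8-O-methyl ether of 22 F4. BCl3 (CH2Cl2, −78 → 0 °C) followed by aqueous work-up would remove the chelated methyl ether, both MOM groups and the acetal in one operation and rejoin the route at 23.

3. Step 3. The β-hydroxy ketone could undergo retro-aldol cleavage or epimerise next to the ketone under TiCl4/pyridine, or acid 7 could decarboxylate on warming. The fallback makes the ester bond first and keeps the carboxyl masked. From 4, esterification with mono-tert-butyl malonate (DCC, DMAP) would give tert-butyl (2R,3R)-3-methyl-4-oxohexan-2-yl propanedioate F5. Intramolecular Knoevenagel condensation (TiCl4, pyridine, 0 °C) would give tert-butyl (5S,6R)-4-ethyl-5,6-dimethyl-2-oxo-5,6-dihydro-2H-pyran-3-carboxylate F6. CF3CO2H (CH2Cl2, 0 °C) would return 7.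

**Further compounds**
F1 | step 8 | methyl (3R)-4-{methoxy[(5S,6R)-4-ethyl-5,6-dimethyl-2-oxo-5,6-dihydro-2H-pyran-3-yl]methylidene}-3-methyl-5-oxo-5-(phenylsulfanyl)pentanoate (E/Z) | COC(=O)C[C@@H](C)C(C(=O)Sc1ccccc1)=C(OC)C1=C(CC)[C@H](C)[C@@H](C)OC1=O
F2 | step 8 | methyl (3R)-3-[(3R,4S)-6-hydroxy-8-methoxy-3,4,5-trimethyl-1-oxoisochroman-7-yl]butanoate | COC(=O)C[C@@H](C)c1c(O)c(C)c2c(c1OC)C(=O)O[C@H](C)[C@H]2C
F3 | step 14 | O-methyl enol ether of 20 (methoxy on the ketone carbon attached to the lactone; E/Z; all centres as in 20) | O=C(Sc1ccccc1)C([C@@H](C)c1c(OCOC)c(C)c2c(c1OCOC)C(OC)O[C@H](C)[C@H]2C)=C(OC)C1=C(CC)[C@H](C)[C@@H](C)OC1=O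
F4 | step 14 | 8-O-methyl ether of 22 (methoxy ortho to the lactone carbonyl of ring B; all centres as in 22) | COC1O[C@H](C)[C@@H](C)c2c(C)c(OCOC)c([C@H](C)c3c(O)c(C)c4c(c3OC)C(=O)O[C@H](C)[C@H]4C)c(OCOC)c12
F5 | step 3 | tert-butyl (2R,3R)-3-methyl-4-oxohexan-2-yl propanedioate | CC(C)(C)OC(=O)CC(=O)O[C@H](C)[C@H](C(=O)CC)C
F6 | step 3 | tert-butyl (5S,6R)-4-ethyl-5,6-dimethyl-2-oxo-5,6-dihydro-2H-pyran-3-carboxylate | CCC1=C(C(=O)OC(C)(C)C)C(=O)O[C@H](C)[C@H]1C
A1 | direct plan | 3,5-dimethoxy-2-methylbenzaldehyde | COc1cc(C=O)c(C)c(OC)c1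
A2 | direct plan | (2R,3S)-3-(3,5-dimethoxy-2-methylphenyl)butan-2-ol | O[C@H](C)[C@@H](C)c1cc(OC)cc(OC)c1C
A3 | direct plan | (3R,4S)-6,8-dihydroxy-3,4,5-trimethylisochroman-1-one | O=C1O[C@H](C)[C@@H](C)c2c(C)c(O)cc(O)c12
A4 | direct plan | (2R,3S)-3-(3,5-dihydroxy-2-methylphenyl)butan-2-ol | O[C@H](C)[C@@H](C)c1cc(O)cc(O)c1C
A5 | direct plan | (3R,4S)-7-[(1S)-1-{2,6-dihydroxy-4-[(2S,3R)-3-hydroxybutan-2-yl]-3-methylphenyl}ethyl]-6,8-dihydroxy-3,4,5-trimethylisochroman-1-one | O[C@H](C)[C@@H](C)c1cc(O)c([C@H](C)c2c(O)c(C)c3c(c2O)C(=O)O[C@H](C)[C@H]3C)c(O)c1C
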